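## Retrosynthetic overview

- Target ⇒ trans β-hydroxy selenide ⇒ syn 5,6-epoxide ⇒ diacetate alkene: C4=C5 and C6–OH come from a C1–OH-directed epoxidation of C5=C6, selenide opening at C5 and selenoxide syn-elimination towards C4.
- Diacetate ⇒ syn 2,3-epoxy alcohol: the trans C2/C3 diacetate comes from acetate opening of the oxirane at C3 with inversion, then acetylation of C2–OH.
- Epoxy alcohol ⇒ achiral 1-(benzoyloxymethyl)cyclohexa-2,5-dien-1-ol by catalytic enantioselective desymmetrisation: hydroxyl-directed epoxidation of one of two enantiotopic alkenes (Hf(OtBu)4, chiral bishydroxamic acid, cumene hydroperoxide).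
- Dienol ⇒ cyclohexa-2,5-diene-1-carboxylic acid by esterification, enolate hydroxylation, reduction and benzoylation.
- Feature used: in the cyclohexene ring the quaternary carbinol C1 (carrying C7H2OBz) lies between two oxygenated arms, C2–C3 and C6–C5, so removing those oxygens leaves a mirror-symmetric cyclohexa-2,5-dien-1-ol. Ring order: carbocycle bought; oxirane C2–O–C3 (step 5) and oxirane C5–O–C6 (step 8) are made and opened again.

Key step: step 5

## Remarks

- Atom labels used in all names (not lowest locants): C1 quaternary carbinol, C7 its CH2OBz carbon, C2/C3 acetoxy carbons, C4=C5 alkene and C6 carbinol in the target. In dienol 7 the alkenes are C2=C3 and C5=C6 and C4 is CH2.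
- Assumption: acid 1 is purchased; if not, it is one Birch reduction away from benzoic acid.
- Assumption: which antipode of the ligand selects the C2=C3 alkene leading to 9 cannot be predicted with certainty for a cyclic dienol. It is assigned by a test reaction.
- Dienols 5 and 7 are formally arene hydrates. Their work-ups and chromatography are kept neutral to basic (Et3N-washed silica).

## Route

Step 1
Reactants: 1 cyclohexa-2,5-diene-1-carboxylic acid
Product: 2 methyl cyclohexa-2,5-diene-1-carboxylate
Conditions: MeOH, H2SO4 (cat.), rt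
Reagents that add atoms: methanol, CO
Why: Fischer esterification, under which the skipped diene and the doubly allylic C–H should be inert to catalytic acid at room temperature.

Step 2
Reactants: 2 methyl cyclohexa-2,5-diene-1-carboxylate
Product: 4 methyl 1-hydroxycyclohexa-2,5-diene-1-carboxylate, via potassium dienolate 3 (not isolated)
Conditions: KN(SiMe3)2, THF, −78 °C; 2-(benzenesulfonyl)-3-phenyloxaziridine, −78 °C; AcOH quench
Reagents that add atoms: 2-(benzenesulfonyl)-3-phenyloxaziridine, O=S(=O)(N1OC1c1ccccc1)c1ccccc1; KN(SiMe3)2, C[Si](C)(C)[N-][Si](C)(C)C.[K+] (its potassium is found in 3 only)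
Why: Davis oxaziridine α-hydroxylation of an ester enolate, in which the cross-conjugated dienolate takes the electrophilic oxygen at the α-carbon C1 (as in Birch reductive alkylations), so both alkenes stay skipped, and the potassium counter-ion limits addition of the enolate to the sulfonimine co-product.

Step 3
Reactants: 4 methyl 1-hydroxycyclohexa-2,5-diene-1-carboxylate
Product: 5 1-(hydroxymethyl)cyclohexa-2,5-dien-1-ol
Conditions: LiAlH4, Et2O, 0 °C; then H2O, aq NaOH
Reagents that add atoms: none
Why: Hydride reduction of an ester to the primary alcohol, with a basic work-up that should leave the acid-labile bis-allylic tertiary carbinol intact.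

Step 4
Reactants: 5 1-(hydroxymethyl)cyclohexa-2,5-dien-1-ol; 6 benzoyl chloride
Product: 7 (1-hydroxycyclohexa-2,5-dien-1-yl)methyl benzoate
Conditions: BzCl (1.05 equiv), Et3N, CH2Cl2, −20 → 0 °C
Reagents that add atoms: benzoyl chloride (6), ClC(=O)c1ccccc1
Why: Sterically controlled acylation of the primary hydroxyl in the presence of the tertiary one, run with amine base so that no acid reaches the dienol.

Step 5
Reactants: 7 (1-hydroxycyclohexa-2,5-dien-1-yl)methyl benzoate; 8 cumene hydroperoxide
Product: 9 [(1R,2R,3R)-2,3-epoxy-1-hydroxycyclohex-5-en-1-yl]methyl benzoate (oxirane oxygen syn to C1–OH)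
Conditions: Hf(OtBu)4 (10 mol %), C2-symmetric bishydroxamic acid ligand from trans-cyclohexane-1,2-diamine (N,N'-dihydroxy-N,N'-bis(2,2-diarylacetyl) type, 11 mol %; the antipode that gives the (1R,2R,3R)-epoxide), cumene hydroperoxide (1.3 equiv), DMPU, 4 Å MS, toluene, 0 °C
Reagents that add atoms: cumene hydroperoxide (8), CC(C)(OO)c1ccccc1
Why: The tertiary C1 alkoxide and the cumyl peroxide bind side by side on the tetravalent hafnium bishydroxamate, and the activated peroxide oxygen is passed in one concerted event to C2=C3, so the oxirane closes by [2+1] oxygen-atom transfer with both C–O bonds formed together. The closest known reaction type is the hydroxyl-directed asymmetric epoxidation of tertiary allylic alcohols with hafnium bishydroxamate catalysts, including group-selective mono-epoxidation of divinyl carbinols. C2 and C3 are set relative to C1 by the tether to the metal, which allows delivery only to the alkene face syn to C1–O, while C1 becomes stereogenic and its absolute sense, and with it that of all three centres, is fixed by the chiral ligand choosing one of the two enantiotopic alkenes. The step needs enantiotopic-group selectivity, syn facial selectivity and a stop at the mono-epoxide: the first rests on the ligand, the second on the single metal-binding hydroxyl lying on the mirror plane of 7, and the third on the fact that the alkene left in 9 is the one the catalyst disfavours. The small excess of oxidant should convert the minor antipode of 9, whose remaining alkene is the favoured one, into the achiral bis-epoxide and so raise the optical purity of 9. DMPU and molecular sieves temper the Lewis acidity and keep the medium neutral, because ionisation at the bis-allylic C1–O would end in an arene.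

Step 6
Reactants: 9 [(1R,2R,3R)-2,3-epoxy-1-hydroxycyclohex-5-en-1-yl]methyl benzoate
Product: 10 [(1R,2R,3S)-3-acetoxy-1,2-dihydroxycyclohex-5-en-1-yl]methyl benzoate
Conditions: Ti(OiPr)4 (1.5 equiv), AcOH (3 equiv), CH2Cl2, rt
Reagents that add atoms: acetic acid, CC(=O)O
Why: Titanium-alkoxide-mediated C3-selective opening of a 2,3-epoxy alcohol by a carboxylic acid, in which titanium bridges C1–O and the oxirane oxygen and acetate attacks C3, the carbon away from the quaternary centre, in an SN2 way anti to the oxirane, inverting C3 and leaving C2–O syn to C1–OH.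

Step 7
Reactants: 10 [(1R,2R,3S)-3-acetoxy-1,2-dihydroxycyclohex-5-en-1-yl]methyl benzoate
Product: 11 [(1R,2R,3S)-2,3-diacetoxy-1-hydroxycyclohex-5-en-1-yl]methyl benzoate
Conditions: Ac2O (1.2 equiv), pyridine, DMAP (cat.), CH2Cl2, 0 °C
Reagents that add atoms: acetic anhydride, CC(=O)OC(C)=O
Why: Standard acetylation of the secondary C2 hydroxyl, which should outpace the hindered tertiary C1 hydroxyl at 0 °C and touches no stereocentre.

Step 8
Reactants: 11 [(1R,2R,3S)-2,3-diacetoxy-1-hydroxycyclohex-5-en-1-yl]methyl benzoate
Product: 12 [(1S,2R,3S,5S,6S)-2,3-diacetoxy-5,6-epoxy-1-hydroxycyclohexyl]methyl benzoate (oxirane oxygen syn to C1–OH)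
Conditions: VO(acac)2 (5 mol %), tBuOOH (decane, 1.5 equiv), CH2Cl2, 0 °C → rt
Reagents that add atoms: tert-butyl hydroperoxide, CC(C)(C)OO
Why: Vanadium-catalysed hydroxyl-directed epoxidation of a cyclic allylic alcohol, in which the vanadate ester of C1–OH delivers oxygen to the syn face of C5=C6 and so sets C5 and C6.

Step 9
Reactants: 12 [(1S,2R,3S,5S,6S)-2,3-diacetoxy-5,6-epoxy-1-hydroxycyclohexyl]methyl benzoate; 13 diphenyl diselenide
Product: 14 [(1S,2R,3S,5R,6R)-2,3-diacetoxy-1,6-dihydroxy-5-(phenylselanyl)cyclohexyl]methyl benzoate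
Conditions: (PhSe)2 (0.6 equiv), NaBH4, EtOH–THF, 0 °C → rt
Reagents that add atoms: diphenyl diselenide (13), c1ccc([Se][Se]c2ccccc2)cc1
Why: Epoxide opening by sodium benzeneselenolate (first half of the epoxide-to-allylic-alcohol transposition), an SN2 attack expected at C5, the carbon remote from the quaternary and β-oxygenated C1, anti to the oxirane, giving C5–Se trans to the retained C6–OH.

Step 10
Reactants: 14 [(1S,2R,3S,5R,6R)-2,3-diacetoxy-1,6-dihydroxy-5-(phenylselanyl)cyclohexyl]methyl benzoate
Product: 16 [(1S,2R,3S,6S)-2,3-diacetoxy-1,6-dihydroxycyclohex-4-en-1-yl]methyl benzoate, via selenoxide 15 (not isolated)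
Conditions: NaIO4, NaHCO3, THF–H2O, 0 → 40 °C
Reagents that add atoms: NaIO4, [Na+].[O-][I](=O)(=O)=O (its oxygen is found in 15 only)
Why: Selenide oxidation and selenoxide syn-elimination, which in β-hydroxy selenoxides runs away from the carbinol carbon, so the C4–H syn to selenium is removed, C4=C5 forms and no stereocentre is touched.

## Compound list

1 | cyclohexa-2,5-diene-1-carboxylic acid | OC(=O)C1C=CCC=C1 | starting material
2 | methyl cyclohexa-2,5-diene-1-carboxylate | COC(=O)C1C=CCC=C1 | intermediate
3 | potassium dienolate of 2 | COC([O-])=C1C=CCC=C1.[K+] | intermediate (not isolated)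
4 | methyl 1-hydroxycyclohexa-2,5-diene-1-carboxylate | COC(=O)C1(O)C=CCC=C1 | intermediate
5 | 1-(hydroxymethyl)cyclohexa-2,5-dien-1-ol | OCC1(O)C=CCC=C1 | intermediate
6 | benzoyl chloride | ClC(=O)c1ccccc1 | starting material
7 | (1-hydroxycyclohexa-2,5-dien-1-yl)methyl benzoate | OC1(COC(=O)c2ccccc2)C=CCC=C1 | intermediate
8 | cumene hydroperoxide | CC(C)(OO)c1ccccc1 | starting material
9 | [(1R,2R,3R)-2,3-epoxy-1-hydroxycyclohex-5-en-1-yl]methyl benzoate | O1[C@@H]2CC=C[C@@](O)(COC(=O)c3ccccc3)[C@H]12 | intermediate
10 | [(1R,2R,3S)-3-acetoxy-1,2-dihydroxycyclohex-5-en-1-yl]methyl benzoate | CC(=O)O[C@H]1CC=C[C@@](O)(COC(=O)c2ccccc2)[C@@H]1O | intermediate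
11 | [(1R,2R,3S)-2,3-diacetoxy-1-hydroxycyclohex-5-en-1-yl]methyl benzoate | CC(=O)O[C@H]1CC=C[C@@](O)(COC(=O)c2ccccc2)[C@@H]1OC(C)=O | intermediate
12 | [(1S,2R,3S,5S,6S)-2,3-diacetoxy-5,6-epoxy-1-hydroxycyclohexyl]methyl benzoate | CC(=O)O[C@H]1C[C@@H]2O[C@@H]2[C@@](O)(COC(=O)c3ccccc3)[C@@H]1OC(C)=O | intermediate
13 | diphenyl diselenide | c1ccc([Se][Se]c2ccccc2)cc1 | starting material
14 | [(1S,2R,3S,5R,6R)-2,3-diacetoxy-1,6-dihydroxy-5-(phenylselanyl)cyclohexyl]methyl benzoate | CC(=O)O[C@H]1C[C@@H]([Se]c2ccccc2)[C@H](O)[C@@](O)(COC(=O)c3ccccc3)[C@@H]1OC(C)=O | intermediate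
15 | [(1S,2R,3S,5R,6R)-2,3-diacetoxy-5-(benzeneseleninyl)-1,6-dihydroxycyclohexyl]methyl benzoate (selenoxide, either configuration at selenium) | CC(=O)O[C@H]1C[C@@H]([Se](=O)c2ccccc2)[C@H](O)[C@@](O)(COC(=O)c3ccccc3)[C@@H]1OC(C)=O | intermediate (not isolated)
16 | [(1S,2R,3S,6S)-2,3-diacetoxy-1,6-dihydroxycyclohex-4-en-1-yl]methyl benzoate | CC(=O)O[C@H]1C=C[C@H](O)[C@@](O)(COC(=O)c2ccccc2)[C@@H]1OC(C)=O | target

## Step count and risks

Total step count: 10. Longest linear sequence: 10 steps (1 to 16).

**Step 5 (key step).** Three things may go wrong: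
- The ligand may discriminate poorly between the two enantiotopic alkenes of a nearly flat cyclic dienol.
- The Lewis-acidic metal may ionise the bis-allylic C1–O bond, after which loss of a C4 proton aromatises the ring.
- Epoxidation may run on to the bis-epoxide and cost material.

Fallback, from 7 and back at 11 (or at 10): 7 is epoxidised without a chiral ligand (VO(acac)2, 1.0 equiv tBuOOH, toluene, 0 °C). This should give the syn mono-epoxide as the racemate, that is 9 together with its antipode [(1S,2S,3S)-2,3-epoxy-1-hydroxycyclohex-5-en-1-yl]methyl benzoate F1. Opening under the conditions of step 6 gives 10 together with its antipode [(1S,2S,3R)-3-acetoxy-1,2-dihydroxycyclohex-5-en-1-yl]methyl benzoate F2. A lipase-catalysed acyl transfer (Pseudomonas cepacia lipase or Candida antarctica lipase B, vinyl acetate, tert-butyl methyl ether, 30 °C) then resolves the pair at the secondary C2–OH. By the Kazlauskas rule, with the quaternary C1 as the large group, 10 is expected to be the faster antipode and would be acetylated to 11, leaving F2 to be removed by chromatography. If the enzyme prefers the other hand and acetylates F2 to [(1S,2S,3R)-2,3-diacetoxy-1-hydroxycyclohex-5-en-1-yl]methyl benzoate F3, unreacted 10 is separated and enters step 7.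

**Step 9.** Two things may go wrong:
- Attack may go to C6 instead of C5. The trans-diaxial pathway to C5 passes through the ring conformer with both acetates and C7 axial, whereas the more comfortable conformer directs diaxial attack to C6.
- The basic ethanolic selenolate/borate medium may cause ethanolysis or migration of the acetates and the benzoate.

**Step 6.** Two things may go wrong:
- Once the oxirane is activated, the carbonyl oxygen of the benzoate may attack C2 from the face anti to the oxirane through a six-membered acyloxonium ion, inverting the wrong carbon.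
- Acetate may attack C2 directly.

Fallback, from 9 and back at 10: the participating group is removed before the opening. Methanolysis (K2CO3, MeOH, 0 °C) gives the epoxy diol (1R,2R,3R)-2,3-epoxy-1-(hydroxymethyl)cyclohex-5-en-1-ol F4. Acetate opening at C3 (Ti(OiPr)4, AcOH, CH2Cl2, rt, or CsOAc with AcOH in DMF at 60 °C) gives (1R,2R,3S)-3-acetoxy-1-(hydroxymethyl)cyclohex-5-ene-1,2-diol F5. Benzoylation of the primary hydroxyl only (BzCl, Et3N, CH2Cl2, −40 °C) returns 10. An acetyl shift between O3 and O2 in F5 would be harmless, since step 7 acetylates whichever of the two is free.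

## Further compounds

F1 | step 5 | [(1S,2S,3S)-2,3-epoxy-1-hydroxycyclohex-5-en-1-yl]methyl benzoate (antipode of 9) | O1[C@H]2CC=C[C@](O)(COC(=O)c3ccccc3)[C@@H]12
F2 | step 5 | [(1S,2S,3R)-3-acetoxy-1,2-dihydroxycyclohex-5-en-1-yl]methyl benzoate (antipode of 10) | CC(=O)O[C@@H]1CC=C[C@](O)(COC(=O)c2ccccc2)[C@H]1O
F3 | step 5 | [(1S,2S,3R)-2,3-diacetoxy-1-hydroxycyclohex-5-en-1-yl]methyl benzoate (antipode of 11) | CC(=O)O[C@@H]1CC=C[C@](O)(COC(=O)c2ccccc2)[C@H]1OC(C)=O
F4 | step 6 | (1R,2R,3R)-2,3-epoxy-1-(hydroxymethyl)cyclohex-5-en-1-ol | O1[C@@H]2CC=C[C@@](O)(CO)[C@H]12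
F5 | step 6 | (1R,2R,3S)-3-acetoxy-1-(hydroxymethyl)cyclohex-5-ene-1,2-diol | CC(=O)O[C@H]1CC=C[C@@](O)(CO)[C@@H]1O
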